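the same everywhere: substrate 0.073 M; free catalyst 0.2 mol%

|  | reagent | temperature | remark | time |
|---|---|---|---|---|
| blue | 5 equiv | 25 °C | the very flask that is asked about, followed so far |  |
| ochre | 5 equiv | 31 °C | run made earlier |  |
| flask | 5.00 equiv | 25 °C |  | 2.0 h |

| run | time / min | product / % | substrate / % |
|---|---|---|---|
| blue | 12.0 | 53.4 | 46.0 |
| blue | 30.0 | 62.9 | 36.1 |
| blue | 60.0 | 65.0 | 35.3 |
| blue | 90.0 | 64.0 | 35.4 |
| ochre | 12.0 | 58.7 | 39.2 |
| ochre | 30.0 | 66.5 | 33.8 |
| ochre | 60.0 | 68.1 | 30.3 |
| ochre | 90.0 | 67.2 | 30.8 |

(standard deviation of a reading: 1 percentage point)

- south-east: change nothing and wait 40 min more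
- north: at 2.0 h add free catalyst, 100% of the amount charged, then wait 40 min
- north-west: at 2.0 h add reagent, 50.0% of the amount charged, then wait 40 min
- west: at 2.0 h raise the temperature by 15 K, then wait 40 min

- amounts and yields of product count crystals too
- given per volume of solution although it is solid: crystals
- additions leave the volume as it is
- reactions considered so far: reagent + free catalyst <-> catalyst intermediate A; substrate + catalyst intermediate A <-> catalyst intermediate B; catalyst intermediate B -> catalyst intermediate C; catalyst intermediate C -> free catalyst + product; crystals <-> product; 2 reagent -> homo dimer

* product, in percent of the substrate first charged, at 2.0 h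
* the remedy with the largest gain of product, or "none" below 2 percentage points (south-east / north / north-west / west / none)
* product present, in percent of the substrate first charged, after south-east
* product present, in percent of the substrate first charged, after west

- A small charge, 0.2 mol% of free catalyst, does the work in the blue flask, and the cycle returns it after each turn. Taking the main step first, each product costs one reagent, so 5.00 equiv of reagent should be enough for the substrate charged.
- The blue flask stops instead. From 60.0 min to 90.0 min product stays near 64.5% and substrate near 35.3%, and these sum to about the charge. My reckoning takes the listed steps at face value: catalyst survives, so reagent must have gone elsewhere.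
- Dimerisation is the one more process. Write R for reagent in equivalents of substrate. The catalyst's take is pseudo-first-order in R, while the take of dimerisation goes with R squared. The two are equal at R = r, so a reagent lost at level R becomes product with chance r/(r+R). Summed from the charge E down to nil, this gives product P = r·ln(1 + E/r).
- This equation holds r on both sides, so it is solved by iteration. Putting 0.297 in as a first answer returns 0.224. Further rounds pass 0.205 and 0.199, and arrive at 0.198 equivalents: the crossover level, the reagent level at which catalyst and dimerisation take equal amounts. On this reckoning reagent is the limiting reagent of the blue flask: its charge stands far above r, and 12.9% of it ends in product, the rest in homo dimer.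
- Crystals count as product, so they drop out of the reckoning. The warmer ochre flask stops higher, near 67.6%, but it was warm from the start, while west raises the temperature of the blue flask at 2.0 h, after the readings have gone flat.
- My reckoning for the blue flask: 64.5% at 2.0 h, with waiting, heat and catalyst gaining nothing. Adding 50.0% of the reagent charge offers 51.7% of the substrate charge, so the substrate left caps the gain at about 35.3%.
- The forecast gives 64.5%, 64.7% after waiting and 65.2% after heating, and it chooses north, where mine chooses north-west. Its grounds: “The stop fits exponential loss of active catalyst”.
- The blue flask gives 65.3%, and 65.3% and 65.3% after waiting and heating. The best remedy is north-west, gaining 35 percentage points, against 0 points for north. At 120 min reagent stands at 0% of its charge and substrate at 34.7%. The crossover level put to use once more: E/r is 25.3, the start ratio of dimerisation to catalyst as read from the blue plateau, and the forward steps at the start give 22.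

    reagent + free catalyst ⇌ catalyst intermediate A (K = 13.0 M⁻¹, k = 8.60 M⁻¹ s⁻¹, Ea = 49.0 kJ mol⁻¹, ΔH = −32.0 kJ mol⁻¹)
    substrate + catalyst intermediate A ⇌ catalyst intermediate B (K = 36.0 M⁻¹, k = 2000 M⁻¹ s⁻¹, Ea = 35.0 kJ mol⁻¹, ΔH = −15.0 kJ mol⁻¹)
    catalyst intermediate B → catalyst intermediate C (k = 730 s⁻¹, Ea = 55.0 kJ mol⁻¹)
    catalyst intermediate C → free catalyst + product (k = 9.10 s⁻¹, Ea = 69.0 kJ mol⁻¹)
    crystals ⇌ product, rate k5*(cs5 - [product]) while solid is left; crystals form when [product] > cs5 (solubility = 42.0 mM, k = 1.00 s⁻¹)
    2 reagent → homo dimer (k = 0.0380 M⁻¹ s⁻¹, Ea = 43.0 kJ mol⁻¹)
    (constants at 25 °C)

- Second flask: the neighbour with 0.08 mol% of free catalyst. The catalyst's take scales with its charge, so r becomes 0.0791 equivalents, and P = r·ln(1 + E/r) gives 32.9% of the substrate.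
- That neighbour gives 33.6%, with 0.050% of its reagent left.

Readings and results are simulated on assumed constants, and the scatter is random.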